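**Retrosynthetic overview**

1. The target is 19-acetoxy-ent-labda-8(17),13-dien-15,16-olide. The last transform removes the exocyclic C8=C17 methylene to give a 17-nor C8 ketone (methylenation comes last).
2. The key disconnection is C9–C11. The ring B C8 ketone, activated at C9 by a formyl group (a 1,3-dicarbonyl), adds to 4-vinylfuran-2(5H)-one, whose vinyl terminus becomes C11. In one flask the 1,6-addition, loss of the formyl carbon as methyl formate and protonation of the C8/C9 enolate take place, and the protonation fixes C9.
3. The enabling feature is the exocyclic C8=C17 methylene on ring B next to C9. It is the retron of a C8 ketone, which makes C9 acidic, lets its configuration be erased and reset, and biases the side chain to the equatorial position beside the axial C20 methyl on C10. The second part of the feature is the butenolide ring (C13=C14–C15(=O)–O–C16), whose conjugation can be extended through C12 to C11.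
4. The formyl ketone comes from andrographolide by C–C cleavage: dehydration (moves the side-chain alkene to C11=C12), 19-O-acetylation, C3 deoxygenation, then ozonolysis of C8=C17 and C11=C12. The old C11 stays on C9 as the activating formyl group.
5. No ring is formed in the route. Rings A and B with C4, C5 and C10 come intact from andrographolide, and the lactone ring comes from 4-bromofuran-2(5H)-one (Stille vinylation).

Key step: step 7

Remark: atoms are numbered as in the ent-labdane skeleton (C19 = oxygenated carbon on C4, C20 = methyl on C10, C17 = methylene carbon on C8), and formyl ketone 6 is written as its hydroxymethylene (enol) tautomer, the usual form of 2-formylcycloalkanones.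

**Route**

Step 1
Reactants: 1 andrographolide
Product: 2 14-deoxy-11,12-didehydroandrographolide (3α,19-dihydroxy-ent-labda-8(17),11E,13-trien-16,15-olide)
Conditions: Al2O3 (neutral, activated), pyridine, reflux
Reagents that add atoms: none
Why: Vinylogous dehydration (1,4-elimination of the allylic C14 hydroxyl and a C11 hydrogen) should move the side-chain alkene to C11=C12 (E, in conjugation with the new C13=C14 butenolide), the position needed for later cleavage at C11; the C14 stereocentre is destroyed and C4, C5, C9, C10 are untouched.

Step 2
Reactants: 2 14-deoxy-11,12-didehydroandrographolide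
Product: 3 19-O-acetyl-14-deoxy-11,12-didehydroandrographolide
Conditions: Ac2O (1.1 equiv), pyridine, CH2Cl2, −20 → 0 °C
Reagents that add atoms: acetic anhydride, CC(=O)OC(C)=O
Why: Selective O-acylation of the primary C19 hydroxyl over the secondary C3 hydroxyl (flanked by quaternary C4) should install the acetate of the target, which also serves as the only protecting group; no stereocentre is formed.

Step 3
Reactants: 3 19-O-acetyl-14-deoxy-11,12-didehydroandrographolide
Product: 4 19-acetoxy-3α-[(1H-imidazol-1-ylcarbonothioyl)oxy]-ent-labda-8(17),11E,13-trien-16,15-olide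
Conditions: TCDI, DMAP (cat.), ClCH2CH2Cl, 70 °C
Reagents that add atoms: 1,1'-thiocarbonyldiimidazole, S=C(n1ccnc1)n1ccnc1
Why: Thioacylation of the remaining hindered C3 hydroxyl gives the imidazolide needed for a Barton–McCombie deoxygenation; the C–O bond is not touched, so C3 keeps its configuration.

Step 4
Reactants: 4 19-acetoxy-3α-[(1H-imidazol-1-ylcarbonothioyl)oxy]-ent-labda-8(17),11E,13-trien-16,15-olide
Product: 5 19-acetoxy-ent-labda-8(17),11E,13-trien-16,15-olide
Conditions: Bu3SnH (slow addition), AIBN (cat.), toluene, 100 °C
Reagents that add atoms: none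
Why: Barton–McCombie radical deoxygenation (stannyl radical adds to C=S, β-scission gives the secondary C3 radical, hydrogen transfer from Bu3SnH) should turn C3 into a methylene so that it is no longer a stereocentre; a low hydride concentration favours attack at the thiocarbonyl over hydrostannation of the diene lactone.

Step 5
Reactants: 5 19-acetoxy-ent-labda-8(17),11E,13-trien-16,15-olide
Product: 6 19-acetoxy-8-oxo-12,13,14,15,16,17-hexanor-ent-labdan-11-al as its (Z)-9-(hydroxymethylene) tautomer
Conditions: O3, Sudan Red 7B, CH2Cl2, −78 °C; then PPh3, −78 → 23 °C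
Reagents that add atoms: ozone, [O-][O+]=O
Why: Ozonolysis with reductive work-up should cleave the two electron-rich alkenes C8=C17 and C11=C12 before the electron-poor butenolide alkene (the dye marks the end point), leaving a C8 ketone and the old C11 as an aldehyde on C9, which tautomerise to the hydrogen-bonded hydroxymethylene ketone; C9 becomes sp2 for the time being and C4, C5, C10 are untouched.

Step 6
Reactants: 7 4-bromofuran-2(5H)-one
Product: 8 4-vinylfuran-2(5H)-one
Conditions: tributyl(vinyl)stannane, Pd(PPh3)4 (cat.), BHT, toluene, 80 °C
Reagents that add atoms: tributyl(vinyl)stannane, C=C[Sn](CCCC)(CCCC)CCCC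
Why: Stille coupling of the vinylogous acyl bromide (ready oxidative addition to zerovalent palladium) under neutral conditions should give the base-sensitive vinylbutenolide, to be used promptly; no stereocentre is formed.

Step 7
Reactants: 6 19-acetoxy-8-oxo-12,13,14,15,16,17-hexanor-ent-labdan-11-al (hydroxymethylene tautomer); 8 4-vinylfuran-2(5H)-one
Product: 10 19-acetoxy-8-oxo-17-nor-ent-labd-13-en-15,16-olide, via C9-formyl Michael adduct 9 (not isolated)
Conditions: 8 (1.5 equiv), DBU (0.3 equiv), MeCN, 23 °C; then MeOH, 23 °C; AcOH quench
Reagents that add atoms: none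
Why: Proposed new method: DBU deprotonates only the C9-formyl/C8-keto 1,3-dicarbonyl of 6 (far more acidic than either butenolide), and this enolate adds through C9 to the unsubstituted vinyl terminus of 8 (the future C11) in a 1,6-addition that releases an aromatic 2-furanolate, which is reprotonated and equilibrated to the conjugated butenolide; methanol then attacks the now non-enolisable aldehyde of 9, and a retro-Claisen fragmentation expels methyl formate and the C8 enolate, which is protonated at C9. The closest known reaction types are the formyl-activated Michael addition of 2-(hydroxymethylene)cycloalkanones to vinyl ketones with deformylation in the same flask and the 1,6-addition of 1,3-dicarbonyl compounds to dienyl acceptors that are unsubstituted at the terminal carbon; new is their combination on a 4-vinylbutenolide and at a ring carbon next to a quaternary centre. No ring is closed. The C9 stereocentre is not fixed by the C–C bond formation: whichever face of the enolate is alkylated in 9, the configuration is erased on deformylation and set by protonation of the C8/C9 enolate on the face opposite the axial C20 methyl, which places the side chain equatorial, the arrangement that enolisation under the same base also favours thermodynamically, so all isomers should funnel into one. Site selectivity for C9 over C7 is secured by the formyl carbon inherited from C11 of andrographolide, 1,6- over 1,4-addition by the fully substituted β-carbon and free terminal methylene of 8, and formyl over ring-ketone attack in the cleavage by the higher electrophilicity of the aldehyde. The irreversible loss of methyl formate should drain the reversible, congested C- (and any O-) Michael equilibria, and buffering by 6 keeps methoxide low so that the C19 acetate should survive.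

Step 8
Reactants: 10 19-acetoxy-8-oxo-17-nor-ent-labd-13-en-15,16-olide
Product: 11 19-acetoxy-ent-labda-8(17),13-dien-15,16-olide (target)
Conditions: Zn, CH2Br2, TiCl4, THF/CH2Cl2, 0 → 23 °C
Reagents that add atoms: dibromomethane, BrCBr
Why: Takai–Lombardo methylenation uses a non-basic titanium methylidene that should convert the ketone to the C8=C17 methylene in preference to the acetate and lactone carbonyls, without enolising C9 or deprotonating the butenolide; no stereocentre is formed.

**Compound list**

1 | andrographolide (3α,14S,19-trihydroxy-ent-labda-8(17),12E-dien-16,15-olide) | C=C1CC[C@@H]2[C@](C)(CO)[C@H](O)CC[C@@]2(C)[C@@H]1C/C=C1/C(=O)OC[C@H]1O | starting material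
2 | 14-deoxy-11,12-didehydroandrographolide (3α,19-dihydroxy-ent-labda-8(17),11E,13-trien-16,15-olide) | C=C1CC[C@@H]2[C@](C)(CO)[C@H](O)CC[C@@]2(C)[C@@H]1/C=C/C1=CCOC1=O | intermediate
3 | 19-O-acetyl-14-deoxy-11,12-didehydroandrographolide (19-acetoxy-3α-hydroxy-ent-labda-8(17),11E,13-trien-16,15-olide) | C=C1CC[C@@H]2[C@](C)(COC(C)=O)[C@H](O)CC[C@@]2(C)[C@@H]1/C=C/C1=CCOC1=O | intermediate
4 | 19-acetoxy-3α-[(1H-imidazol-1-ylcarbonothioyl)oxy]-ent-labda-8(17),11E,13-trien-16,15-olide | C=C1CC[C@@H]2[C@](C)(COC(C)=O)[C@H](OC(=S)n3ccnc3)CC[C@@]2(C)[C@@H]1/C=C/C1=CCOC1=O | intermediate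
5 | 19-acetoxy-ent-labda-8(17),11E,13-trien-16,15-olide | C=C1CC[C@@H]2[C@](C)(COC(C)=O)CCC[C@@]2(C)[C@@H]1/C=C/C1=CCOC1=O | intermediate
6 | 19-acetoxy-8-oxo-12,13,14,15,16,17-hexanor-ent-labdan-11-al, (Z)-9-(hydroxymethylene) tautomer; C4, C5, C10 as in 1 | O=C1CC[C@@H]2[C@](C)(COC(C)=O)CCC[C@@]2(C)/C1=C/O | intermediate
7 | 4-bromofuran-2(5H)-one | O=C1C=C(Br)CO1 | starting material
8 | 4-vinylfuran-2(5H)-one | C=CC1=CC(=O)OC1 | intermediate
9 | 19-acetoxy-9-formyl-8-oxo-17-nor-ent-labd-13-en-15,16-olide (C9 quaternary; side chain trans to the C20 methyl, formyl cis) | O=C1CC[C@@H]2[C@](C)(COC(C)=O)CCC[C@@]2(C)[C@@]1(C=O)CCC1=CC(=O)OC1 | intermediate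
10 | 19-acetoxy-8-oxo-17-nor-ent-labd-13-en-15,16-olide (H-9 trans to the C20 methyl, side chain equatorial) | O=C1CC[C@@H]2[C@](C)(COC(C)=O)CCC[C@@]2(C)[C@@H]1CCC1=CC(=O)OC1 | intermediate
11 | 19-acetoxy-ent-labda-8(17),13-dien-15,16-olide, (4R,5S,9R,10S) | C=C1CC[C@@H]2[C@](C)(COC(C)=O)CCC[C@@]2(C)[C@@H]1CCC1=CC(=O)OC1 | target

**Step count**

Total step count: 8. Longest linear sequence: 7 (steps 1–5, 7, 8).

**Steps most likely to fail**

Step 7. The congested C-alkylation at C9 may stall if the addition reverses faster than the adduct is cleaved. The vinylbutenolide may also oligomerise through its own furanolate, or the acetate may be lost by methanolysis. The fallback uses known chemistry and forms the same C9–C11 bond. It sets out from 6. A formyl-activated Michael addition to the known vinyl ketone 1-[(tert-butyldimethylsilyl)oxy]but-3-en-2-one (Et3N, CH2Cl2, 23 °C) should give the quaternary C9-formyl adduct F1. This is deformylated in the same flask (MeOH, Et3N) to the diketone silyl ether F2, with C9 set by the same enolate protonation. HF·pyridine (THF, 0 °C) should free the α-hydroxy ketone F3. (Triphenylphosphoranylidene)ketene (toluene, 80 °C) then acylates the hydroxyl and closes the butenolide by intramolecular Wittig reaction on the neighbouring side-chain ketone; the ring B ketone is out of reach. The sequence comes back to the route at 10.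

Step 4. Addition of the stannyl radical to the cross-conjugated diene lactone (hydrostannation or reduction of the side chain) may compete with the deoxygenation. The fallback is ionic and sets out from 3. Dess–Martin periodinane (CH2Cl2, 23 °C) should give the 3-ketone F4. Tosylhydrazide (EtOH, 60 °C) should give the tosylhydrazone F5. Catecholborane (CHCl3, 0 °C), then NaOAc·3H2O (reflux), should reduce it to the methylene through the diazene. The sequence comes back to the route at 5.

Step 8. Methylenation of the hindered C8 ketone beside the substituted C9 may be slow, and the titanium reagent may attack the lactone carbonyl instead. The fallback is a Peterson olefination and sets out from 10. Me3SiCH2MgCl with CeCl3 (THF, −78 °C) should add to the ketone to give the β-hydroxysilane F6 (either C8 epimer serves). Aqueous HF in MeCN (23 °C) should induce elimination to the exocyclic alkene. The sequence comes back to the route at 11.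

**Further compounds**

F1 | step 7 | 19-acetoxy-9-formyl-16-[(tert-butyldimethylsilyl)oxy]-14,15,17-trinor-ent-labdane-8,13-dione (C9 quaternary, side chain trans to the C20 methyl) | O=C1CC[C@@H]2[C@](C)(COC(C)=O)CCC[C@@]2(C)[C@@]1(C=O)CCC(=O)CO[Si](C)(C)C(C)(C)C
F2 | step 7 | 19-acetoxy-16-[(tert-butyldimethylsilyl)oxy]-14,15,17-trinor-ent-labdane-8,13-dione | O=C1CC[C@@H]2[C@](C)(COC(C)=O)CCC[C@@]2(C)[C@@H]1CCC(=O)CO[Si](C)(C)C(C)(C)C
F3 | step 7 | 19-acetoxy-16-hydroxy-14,15,17-trinor-ent-labdane-8,13-dione | O=C1CC[C@@H]2[C@](C)(COC(C)=O)CCC[C@@]2(C)[C@@H]1CCC(=O)CO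
F4 | step 4 | 19-acetoxy-3-oxo-ent-labda-8(17),11E,13-trien-16,15-olide | C=C1CC[C@@H]2[C@](C)(COC(C)=O)C(=O)CC[C@@]2(C)[C@@H]1/C=C/C1=CCOC1=O
F5 | step 4 | 19-acetoxy-3-oxo-ent-labda-8(17),11E,13-trien-16,15-olide 3-(4-methylbenzenesulfonyl)hydrazone | C=C1CC[C@@H]2[C@](C)(COC(C)=O)C(=NNS(=O)(=O)c3ccc(C)cc3)CC[C@@]2(C)[C@@H]1/C=C/C1=CCOC1=O
F6 | step 8 | 19-acetoxy-8-hydroxy-17-(trimethylsilyl)-ent-labd-13-en-15,16-olide (C8 epimers) | C[Si](C)(C)CC1(O)CC[C@@H]2[C@](C)(COC(C)=O)CCC[C@@]2(C)[C@@H]1CCC1=CC(=O)OC1
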